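## Retrosynthetic overview

1. The target is (5R,6S,5'S), with the two OH groups trans on the five-membered ring. Open the C7–C7a acyl–pyridine bond to reach an acyclic bromopyridyl 2,3-dihydroxy-3-methylsuccinate. Ring A (pyridine) is bought. Ring B (cyclopentanone) is the only ring made, and it is closed last.
2. Cut C3–C1' (Suzuki–Miyaura) into a 2,5-dibromopyridyl diol diester and an (E,E)-dienylboronate.
3. Key disconnection: both tertiary C–O bonds are made in one enantioselective syn-dihydroxylation of a Z tetrasubstituted aryl(methyl)maleate. Syn addition to the Z alkene becomes the trans-diol once aryl and C7 are tied into ring B.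
4. The maleate comes from 2,5-dibromopyridine, dimethyl acetylenedicarboxylate and MeI by syn-carbocupration and methylation.
5. The boronate comes from (S)-2-methylbutan-1-ol, which supplies the C5' stereocentre, by oxidation/Wittig and then boron-Wittig.

Assumption: the sense of induction in step 2 cannot be predicted. Both antipodes of the catalyst are available from (S,S)- or (R,R)-1,2-diphenylethane-1,2-diamine. The route is written for the antipode that gives (2R,3S)-7, to be checked by anomalous-dispersion X-ray analysis of this dibromide.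

## Route

Step 1
Reactants: 1 2,5-dibromopyridine; 2 dimethyl but-2-ynedioate
Product: 6 dimethyl (Z)-2-(2,5-dibromopyridin-4-yl)-3-methylbut-2-enedioate, via 2,5-dibromo-4-lithiopyridine 3 (not isolated), via (2,5-dibromopyridin-4-yl)copper 4 (not isolated), via alkenylcopper syn-adduct 5 (not isolated)
Conditions: LiN(iPr)2 (1.05 equiv), THF, −78 °C, 20 min; CuBr·SMe2 (1.1 equiv), −78 °C; 2 (1.1 equiv), −78 → −40 °C; MeI (5 equiv), DMPU, −40 °C → rt
Reagents that add atoms: iodomethane, CI
Why: Directed ortho-lithiation at C4 next to the C5 bromine, Li-to-Cu exchange, syn-carbocupration of the symmetric ynedioate and C-methylation of the alkenylcopper with retention place aryl and methyl on the same side (Z, ester groups cis), which follows the known organocopper/acetylenedicarboxylate/MeI route to 2-substituted 3-methylmaleates.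

Step 2
Reactants: 6 dimethyl (Z)-2-(2,5-dibromopyridin-4-yl)-3-methylbut-2-enedioate
Product: 7 dimethyl (2R,3S)-2-(2,5-dibromopyridin-4-yl)-2,3-dihydroxy-3-methylbutanedioate
Conditions: KMnO4 (1.5 equiv, powdered), 2,2'-(piperazine-1,4-diyl)bis[trans-1,3-bis(3,5-di-tert-butylbenzyl)-4,5-diphenyl-4,5-dihydro-1H-imidazol-3-ium] dichloride (5 mol %, enantiomer chosen for the configuration of 7), MTBE, −30 °C, 24 h; pH 7 buffer, 0 °C, filter off MnO2
Reagents that add atoms: potassium permanganate, [K+].[O-][Mn](=O)(=O)=O
Why: Proposed new method: the lipophilic chiral dication carries MnO4− into MTBE as a tight ion pair, the low-LUMO Z alkene (whose two cis ester groups dock on the dication) takes up permanganate in a concerted suprafacial [3+2] addition on one enantiotopic face to give a cyclic manganate ester of pentavalent manganese, and hydrolysis at Mn–O releases the syn-diol, so both C–O bonds and both stereocentres (2R,3S) are set at once with the relative configuration fixed by the Z geometry and with ketol over-oxidation impossible because no carbinol C–H exists; the closest known reaction type is chiral-cation phase-transfer permanganate dihydroxylation of 2-arylacrylates and trisubstituted enoates, which has not been shown on a tetrasubstituted 2-aryl-3-methylmaleate.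

Step 3
Reactants: 8 (S)-2-methylbutan-1-ol
Product: 10 (2E,4S)-2,4-dimethylhex-2-enal, via (S)-2-methylbutanal 9 (not isolated)
Conditions: 2,2,6,6-tetramethylpiperidine-1-oxyl (10 mol %), PhI(OAc)2 (1.1 equiv), CH2Cl2, 0 °C → rt; then Ph3P=C(CH3)CHO (1.3 equiv), 40 °C, 24 h
Reagents that add atoms: 2-(triphenyl-λ5-phosphanylidene)propanal, CC(C=O)=P(c1ccccc1)(c1ccccc1)c1ccccc1
Why: The nitroxyl-catalysed oxidation stops at the aldehyde, and the Wittig reaction of the stabilised formyl ylide in the same flask gives the E trisubstituted enal without handling the volatile, epimerisable aldehyde, so the stereocentre comes unchanged from the chiral-pool alcohol.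

Step 4
Reactants: 10 (2E,4S)-2,4-dimethylhex-2-enal; 11 bis(4,4,5,5-tetramethyl-1,3,2-dioxaborolan-2-yl)methane
Product: 13 2-[(1E,3E,5S)-3,5-dimethylhepta-1,3-dien-1-yl]-4,4,5,5-tetramethyl-1,3,2-dioxaborolane, via lithiated bis(boryl)methane 12 (not isolated)
Conditions: 2,2,6,6-tetramethylpiperidine (1.25 equiv), nBuLi (1.2 equiv), THF, 0 °C; 11 (1.2 equiv), 0 °C; 10, −78 °C → rt
Reagents that add atoms: none
Why: In this boron-Wittig olefination the α-diboryl carbanion adds 1,2 to the enal, and syn B–O elimination from the less crowded adduct gives the E alkenylboronate without touching the stereocentre or the existing E alkene.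

Step 5
Reactants: 7 dimethyl (2R,3S)-2-(2,5-dibromopyridin-4-yl)-2,3-dihydroxy-3-methylbutanedioate; 13 2-[(1E,3E,5S)-3,5-dimethylhepta-1,3-dien-1-yl]-4,4,5,5-tetramethyl-1,3,2-dioxaborolane
Product: 14 dimethyl (2R,3S)-2-{5-bromo-2-[(1E,3E,5S)-3,5-dimethylhepta-1,3-dien-1-yl]pyridin-4-yl}-2,3-dihydroxy-3-methylbutanedioate
Conditions: 13 (1.05 equiv), Pd(dppf)Cl2 (5 mol %), K3PO4 (2 equiv), THF/H2O 10:1, 45 °C
Reagents that add atoms: none
Why: In this Suzuki–Miyaura coupling zerovalent palladium inserts faster into the C2–Br bond next to nitrogen than into the C5–Br bond shielded by the adjacent quaternary carbon, the alkenyl geometry is retained, and the fully substituted carbinol centres cannot epimerise.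

Step 6
Reactants: 14 dimethyl (2R,3S)-2-{5-bromo-2-[(1E,3E,5S)-3,5-dimethylhepta-1,3-dien-1-yl]pyridin-4-yl}-2,3-dihydroxy-3-methylbutanedioate
Product: 17 methyl (5R,6S)-3-[(1E,3E,5S)-3,5-dimethylhepta-1,3-dien-1-yl]-5,6-dihydroxy-6-methyl-7-oxo-6,7-dihydro-5H-cyclopenta[c]pyridine-5-carboxylate, via bis(chloromagnesium) diolate 15 (not isolated), via pyridylmagnesium chloride 16 (not isolated)
Conditions: MeMgCl (2.05 equiv), LiCl (2 equiv), THF, −40 °C, 15 min; iPrMgCl·LiCl (1.2 equiv), −40 → −10 °C, 1 h; sat. aq NH4Cl, −40 °C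
Reagents that add atoms: none
Why: In this Parham-type cyclisation the two OH groups are first masked as magnesium alkoxides, alkoxide-assisted Br/Mg exchange then gives a pyridyl Grignard that can reach only the ester on C3 of the succinate (5-exo acyl substitution, since the other ester would need a four-membered ring), and closing ring B leaves both stereocentres untouched while turning the acyclic syn-diol into the trans-diol of the target.

## Compound list

1 | 2,5-dibromopyridine | Brc1ccc(Br)nc1 | starting material
2 | dimethyl but-2-ynedioate | COC(=O)C#CC(=O)OC | starting material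
3 | 2,5-dibromo-4-lithiopyridine | [Li]c1cc(Br)ncc1Br | intermediate (not isolated)
4 | (2,5-dibromopyridin-4-yl)copper | [Cu]c1cc(Br)ncc1Br | intermediate (not isolated)
5 | alkenylcopper syn-adduct: dimethyl 2-cuprio-3-(2,5-dibromopyridin-4-yl)but-2-enedioate, ester groups cis | COC(=O)/C([Cu])=C(\C(=O)OC)c1cc(Br)ncc1Br | intermediate (not isolated)
6 | dimethyl (Z)-2-(2,5-dibromopyridin-4-yl)-3-methylbut-2-enedioate | COC(=O)/C(C)=C(\C(=O)OC)c1cc(Br)ncc1Br | intermediate
7 | dimethyl (2R,3S)-2-(2,5-dibromopyridin-4-yl)-2,3-dihydroxy-3-methylbutanedioate | COC(=O)[C@@](C)(O)[C@@](c1cc(Br)ncc1Br)(O)C(=O)OC | intermediate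
8 | (S)-2-methylbutan-1-ol | CC[C@H](C)CO | starting material
9 | (S)-2-methylbutanal | CC[C@H](C)C=O | intermediate (not isolated)
10 | (2E,4S)-2,4-dimethylhex-2-enal | CC[C@H](C)/C=C(\C)C=O | intermediate
11 | bis(4,4,5,5-tetramethyl-1,3,2-dioxaborolan-2-yl)methane | CC1(C)OB(CB2OC(C)(C)C(C)(C)O2)OC1(C)C | starting material
12 | lithiated bis(boryl)methane: [bis(4,4,5,5-tetramethyl-1,3,2-dioxaborolan-2-yl)methyl]lithium | [Li]C(B1OC(C)(C)C(C)(C)O1)B1OC(C)(C)C(C)(C)O1 | intermediate (not isolated)
13 | 2-[(1E,3E,5S)-3,5-dimethylhepta-1,3-dien-1-yl]-4,4,5,5-tetramethyl-1,3,2-dioxaborolane | CC[C@H](C)/C=C(C)/C=C/B1OC(C)(C)C(C)(C)O1 | intermediate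
14 | dimethyl (2R,3S)-2-{5-bromo-2-[(1E,3E,5S)-3,5-dimethylhepta-1,3-dien-1-yl]pyridin-4-yl}-2,3-dihydroxy-3-methylbutanedioate | COC(=O)[C@@](C)(O)[C@@](c1cc(/C=C/C(C)=C/[C@@H](C)CC)ncc1Br)(O)C(=O)OC | intermediate
15 | bis(chloromagnesium) diolate of 14 | COC(=O)[C@@](C)(O[Mg]Cl)[C@@](c1cc(/C=C/C(C)=C/[C@@H](C)CC)ncc1Br)(O[Mg]Cl)C(=O)OC | intermediate (not isolated)
16 | pyridylmagnesium chloride formed from 15 by Br/Mg exchange | COC(=O)[C@@](C)(O[Mg]Cl)[C@@](c1cc(/C=C/C(C)=C/[C@@H](C)CC)ncc1[Mg]Cl)(O[Mg]Cl)C(=O)OC | intermediate (not isolated)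
17 | methyl (5R,6S)-3-[(1E,3E,5S)-3,5-dimethylhepta-1,3-dien-1-yl]-5,6-dihydroxy-6-methyl-7-oxo-6,7-dihydro-5H-cyclopenta[c]pyridine-5-carboxylate | CC[C@H](C)/C=C(C)/C=C/c1cc2c(cn1)C(=O)[C@@](C)(O)[C@@]2(O)C(=O)OC | target

## Step count and risks

Total step count: 6. Longest linear sequence: 4 (steps 1, 2, 5, 6). Steps 3 and 4 form the two-step side branch.

**Step 2 (the new reaction).** The alkene is tetrasubstituted and carries an ortho-bromo aryl group. It may therefore react slowly, give modest ee with methyl esters, or undergo some C–C cleavage. Crystalline 7 can be enriched by recrystallisation.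

The fallback uses known chemistry, sets out from 6 and comes back at 7. A racemic flash syn-dihydroxylation with catalytic RuCl3 and NaIO4 in EtOAc/MeCN/H2O at 0 °C gives 7 as a 1:1 mixture with its enantiomer, dimethyl (2S,3R)-2-(2,5-dibromopyridin-4-yl)-2,3-dihydroxy-3-methylbutanedioate F4. The two are separated by preparative SFC on an amylose carbamate chiral phase.

**Step 6.** A magnesium chelate across the two alkoxides favours a rotamer in which aryl and the reacting ester are far apart. iPrMgCl may also attack an ester, and the product aldolate could open by retro-aldol if it is warmed.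

The fallback sets out from 14 and comes back at 17. The diol is masked with TMSOTf and 2,6-lutidine as the bis(trimethylsilyl) ether of 14 F5, whose bulky silyloxy groups prefer the rotamer that brings aryl and ester together. Classical Parham Br/Li exchange with nBuLi in THF at −100 °C gives the aryllithium F6. This closes at once to the bis(trimethylsilyl) ether of the target F7, and HF·pyridine in THF at 0 °C removes both silyl groups.

**Step 1.** The ester-stabilised alkenylcopper 5 may methylate slowly, may lose its geometry through an allenolate, or diisopropylamine may add to 2.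

The fallback sets out from 2 and from 3 (made from 1 as in step 1) and comes back at 6. MeCu, from MeLi and CuBr·SMe2, is added syn to 2 at −78 °C to give the alkenylcopper dimethyl 2-cuprio-3-methylbut-2-enedioate F1. I2 converts this to dimethyl 2-iodo-3-methylbut-2-enedioate with cis ester groups F2. Separately, 3 is transmetalated with ZnCl2 to (2,5-dibromopyridin-4-yl)zinc chloride F3. Negishi coupling of F2 and F3 with Pd(PPh3)4 in THF at rt proceeds with retention at the far more reactive alkenyl iodide.

## Further compounds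

F1 | step 1 | dimethyl 2-cuprio-3-methylbut-2-enedioate, ester groups cis | COC(=O)/C(C)=C(\C(=O)OC)[Cu]
F2 | step 1 | dimethyl 2-iodo-3-methylbut-2-enedioate, ester groups cis | COC(=O)/C(C)=C(\C(=O)OC)I
F3 | step 1 | (2,5-dibromopyridin-4-yl)zinc chloride | Cl[Zn]c1cc(Br)ncc1Br
F4 | step 2 | dimethyl (2S,3R)-2-(2,5-dibromopyridin-4-yl)-2,3-dihydroxy-3-methylbutanedioate | COC(=O)[C@](C)(O)[C@](c1cc(Br)ncc1Br)(O)C(=O)OC
F5 | step 6 | bis(trimethylsilyl) ether of 14 | COC(=O)[C@@](C)(O[Si](C)(C)C)[C@@](c1cc(/C=C/C(C)=C/[C@@H](C)CC)ncc1Br)(O[Si](C)(C)C)C(=O)OC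
F6 | step 6 | aryllithium from F5 | COC(=O)[C@@](C)(O[Si](C)(C)C)[C@@](c1cc(/C=C/C(C)=C/[C@@H](C)CC)ncc1[Li])(O[Si](C)(C)C)C(=O)OC
F7 | step 6 | bis(trimethylsilyl) ether of 17 | CC[C@H](C)/C=C(C)/C=C/c1cc2c(cn1)C(=O)[C@@](C)(O[Si](C)(C)C)[C@@]2(O[Si](C)(C)C)C(=O)OC
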